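**Plan**

1. Each acyl chain (C1' ester carbon, C2', stereocentre C3', alkene carbon C4' carrying CHO and the ethylidene, arm C7'H2–C8'HO) holds a 1,5-dialdehyde around C3'. This is the hydrolysed form of a 2-ethoxy-3,4-dihydro-2H-pyran (O1, C2 = C8', C3 = C7', C4 = C3', C5 = C4', C6 = formyl carbon), a ring the target does not contain. The retrosynthesis closes both chains to such pyrans, cuts the ethylidene carbons back to C5–Br, then cuts C3'–C7' and O1–C8' in each ring to give a (Z)-2-bromo enal and ethyl vinyl ether.
2. The bromo enal arms are cut at C3'=C4' (cross-metathesis) and at the two ester C–O bonds, leaving the acetonide-protected core diol. The core is cut at the ring C–CH(CO2Et)2 bond (Michael addition) and across the cyclopentene into an allenoate and (E)-pent-3-en-2-one ([3+2] annulation).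
3. Forward: the cyclopentene forms first (step 1) and is taken to the core diol carrying a temporary 1,3-dioxane (step 5). The chains are attached as butenoates (step 6), both dihydropyran rings close in one operation (step 9) and are opened again in the last step.
4. Stereochemistry: the ring C–Me and C–O centres come from the chiral phosphine and the (E)-enone, kept through the Baeyer–Villiger migration. The other two ring centres come from thermodynamic all-trans control in the malonate addition. Both C3' centres come from the chiral chromium catalyst, and the (E)-enals from equilibration in the final acid.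

Key step: step 9

Assumption: the catalyst antipode named in step 9 is that expected by analogy with simpler enals to give the (2R,4S)-pyrans; the sense is to be confirmed on the first adduct and the mirror-image catalyst, equally accessible, used if it proves opposite. In step 1 whichever of the two equally accessible catalyst antipodes delivers (4R,5S)-3 is taken, the sense again being confirmed on the first adduct.

**Route**

Step 1
Reactants: 1 ethyl buta-2,3-dienoate; 2 (E)-pent-3-en-2-one
Product: 3 ethyl (4R,5S)-4-acetyl-5-methylcyclopent-1-ene-1-carboxylate (trans)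
Conditions: 4-phenyl-4,5-dihydro-3H-dinaphtho[2,1-c:1',2'-e]phosphepine (10 mol%, enantiomer chosen for the configuration of 3), toluene, rt, slow addition of 1
Reagents that add atoms: none
Why: Phosphine-catalysed allenoate–enone [3+2] annulation, in which the phosphine–allenoate zwitterion bonds through its α-carbon to the enone β-carbon and closes through its γ-carbon onto the enolate carbon, so that the (E)-geometry of 2 becomes the trans C4/C5 relationship while the C2-symmetric binaphthyl phosphepine selects the enone face and fixes both centres.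

Step 2
Reactants: 3 ethyl (4R,5S)-4-acetyl-5-methylcyclopent-1-ene-1-carboxylate; 4 diethyl malonate
Product: 5 diethyl 2-[(1R,2R,3S,4R)-4-acetyl-2-(ethoxycarbonyl)-3-methylcyclopentyl]propanedioate (all-trans)
Conditions: 4 (2 equiv), NaOEt (0.3 equiv), EtOH, rt to 60 °C
Reagents that add atoms: none
Why: Michael addition of malonate to the β-carbon of the cyclopentenecarboxylate is reversible under catalytic ethoxide, the nucleophile approaching anti to the acetyl group and the ester and ketone α-centres equilibrating, so the all-trans cyclopentane, the thermodynamic isomer, should predominate and set the two new ring centres.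

Step 3
Reactants: 5 diethyl 2-[(1R,2R,3S,4R)-4-acetyl-2-(ethoxycarbonyl)-3-methylcyclopentyl]propanedioate
Product: 6 diethyl 2-[(1R,2S,3R,4R)-4-acetoxy-2-(ethoxycarbonyl)-3-methylcyclopentyl]propanedioate
Conditions: mCPBA (2.5 equiv), TFA (cat.), CH2Cl2, rt
Reagents that add atoms: mCPBA, OOC(=O)c1cccc(Cl)c1
Why: Baeyer–Villiger oxidation in which the secondary ring carbon migrates in preference to methyl with retention of configuration, turning the acetyl group into the ring acetate while the esters are inert to the peracid.

Step 4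
Reactants: 6 diethyl 2-[(1R,2S,3R,4R)-4-acetoxy-2-(ethoxycarbonyl)-3-methylcyclopentyl]propanedioate
Product: 7 (1R,2R,3S,4R)-4-(1,3-dihydroxypropan-2-yl)-3-(hydroxymethyl)-2-methylcyclopentan-1-ol
Conditions: LiAlH4 (excess), THF, 0 °C to reflux; Na2SO4·10H2O quench
Reagents that add atoms: none
Why: Exhaustive hydride reduction converts the three ethyl esters into primary alcohols and cleaves the acetate, and none of the four ring stereocentres is touched.

Step 5
Reactants: 7 (1R,2R,3S,4R)-4-(1,3-dihydroxypropan-2-yl)-3-(hydroxymethyl)-2-methylcyclopentan-1-ol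
Product: 8 (1R,2R,3S,4R)-4-(2,2-dimethyl-1,3-dioxan-5-yl)-3-(hydroxymethyl)-2-methylcyclopentan-1-ol
Conditions: Me2C(OMe)2 (1.3 equiv), PPTS (cat.), acetone, rt
Reagents that add atoms: 2,2-dimethoxypropane, COC(C)(C)OC
Why: Acid-catalysed transketalisation is thermodynamically selective for the six-membered 1,3-dioxane of the 2-substituted propane-1,3-diol, since any ketal involving the other two hydroxyls would be seven- or eight-membered.

Step 6
Reactants: 8 core diol acetonide; 9 but-3-enoic acid
Product: 10 bis(but-3-enoate) of 8 (acylated at the ring CH2OH and at the ring secondary OH)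
Conditions: 9 (2.4 equiv), DCC (2.4 equiv), DMAP (0.1 equiv), CH2Cl2, 0 °C to rt
Reagents that add atoms: none
Why: Steglich esterification acylates both the primary and the secondary hydroxyl, and low temperature with little DMAP should keep the β,γ-double bonds from moving into conjugation.

Step 7
Reactants: 10 bis(but-3-enoate) of 8; 11 (E)-but-2-enal (crotonaldehyde)
Product: 12 bis[(E)-5-oxopent-3-enoate] of 8
Conditions: 11 (10 equiv), second-generation Hoveyda–Grubbs catalyst RuCl2(SIMes)(=CH-C6H4-2-O-i-Pr) (10 mol%), 1,4-benzoquinone (cat.), CH2Cl2, 40 °C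
Reagents that add atoms: none
Why: Olefin cross-metathesis between the reactive terminal alkenes and excess crotonaldehyde should give the (E)-enals with loss of propene, the large excess of enal outcompeting ring closure between the two arms and benzoquinone suppressing ruthenium hydride isomerisation.

Step 8
Reactants: 12 bis[(E)-5-oxopent-3-enoate] of 8
Product: 14 bis[(Z)-4-bromo-5-oxopent-3-enoate] of 8, via bis(3,4-dibromo-5-oxopentanoate) 13 (not isolated)
Conditions: Br2 (2.1 equiv), CH2Cl2, −78 °C; then Et3N (2.5 equiv), −78 to 0 °C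
Reagents that add atoms: bromine, BrBr
Why: Bromine adds across each enal double bond and triethylamine then removes the acidic α-proton with loss of the β-bromide (E1cB), giving the thermodynamically preferred (Z)-2-bromo enal with bromine cis to the chain.

Step 9
Reactants: 14 bis[(Z)-4-bromo-5-oxopent-3-enoate] of 8; 15 ethyl vinyl ether
Product: 16 bis{2-[(2R,4S)-5-bromo-2-ethoxy-3,4-dihydro-2H-pyran-4-yl]acetate} of 8 (cis-2,4 in each pyran)
Conditions: 15 (20 equiv), CrCl(L) (10 mol%; L = dianion of (1R,2S)-1-{[3-(1-adamantyl)-2-hydroxy-5-methylbenzylidene]amino}indan-2-ol), 4 Å MS, TBME, rt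
Reagents that add atoms: none
Why: The trivalent chromium centre binds each aldehyde oxygen and lowers the LUMO of the s-cis 1-oxadiene O=C–C(Br)=C, which combines with the electron-rich vinyl ether in a concerted, asynchronous inverse-electron-demand hetero-Diels–Alder reaction, the vinyl ether CH2 bonding to C3' and the carbonyl oxygen to the ethoxy-bearing carbon. The closest known reaction is the cycloaddition of (E)-enals, α-bromo enals included, with ethyl vinyl ether under tridentate Schiff-base chromium chloride catalysis. Each of the two 3,4-dihydro-2H-pyran rings is closed by this intermolecular [4+2] cycloaddition, which makes the C3'–C7' and O1–C8' bonds of a ring together. C4 of each pyran (C3' of the chain) is set by the catalyst, which shields one face of the bound oxadiene, and the acetal centre C2 by the endo approach of the ethoxy group, which places it cis to the C4 substituent. The step needs catalyst control that ignores the distant core (secured because the arms are remote from the ring centres and react independently), the correct regiochemistry (secured by the polarisation of the two partners) and a reactive heterodiene (secured by the α-bromine and by the (Z)-geometry, which keeps the β-substituent trans to the formyl group).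

Step 10
Reactants: 16 bis(5-bromo-2-ethoxy-dihydropyranyl)acetate of 8; 17 4,4,5,5-tetramethyl-2-vinyl-1,3,2-dioxaborolane
Product: 18 bis{2-[(2R,4S)-2-ethoxy-5-vinyl-3,4-dihydro-2H-pyran-4-yl]acetate} of 8
Conditions: 17 (3 equiv), Pd(PPh3)4 (10 mol%), K3PO4 (4 equiv), THF/H2O, 60 °C
Reagents that add atoms: none
Why: Suzuki–Miyaura coupling of the two alkenyl bromides with the vinylboronate under zerovalent palladium catalysis adds the two missing carbons of each chain and leaves esters, acetals and the C4 centres untouched.

Step 11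
Reactants: 18 bis(2-ethoxy-5-vinyl-dihydropyranyl)acetate of 8
Product: 19 CNP0313563.1, the bis[(3S,4E)-4-formyl-3-(2-oxoethyl)hex-4-enoate] of tetraol 7 at the ring CH2OH and the ring secondary OH
Conditions: 1 M aq. HCl/THF (1:5), 0 °C to rt
Reagents that add atoms: water, O
Why: Acetal and dienol ether hydrolysis, in which each 2-oxy-diene is protonated at the vinyl terminus, water opens the oxocarbenium ion and the ethoxy acetal to release the 1,5-dialdehyde with the thermodynamically preferred (E)-ethylidene enal, the same medium cleaves the acetonide, and C3' is not enolisable and keeps its configuration.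

**Compound list**

1 | ethyl buta-2,3-dienoate | C=C=CC(=O)OCC | starting material
2 | (E)-pent-3-en-2-one | C/C=C/C(C)=O | starting material
3 | ethyl (4R,5S)-4-acetyl-5-methylcyclopent-1-ene-1-carboxylate | CCOC(=O)C1=CC[C@@H](C(C)=O)[C@@H]1C | intermediate
4 | diethyl malonate | CCOC(=O)CC(=O)OCC | starting material
5 | diethyl 2-[(1R,2R,3S,4R)-4-acetyl-2-(ethoxycarbonyl)-3-methylcyclopentyl]propanedioate | CCOC(=O)[C@@H]1[C@@H](C)[C@H](C(C)=O)C[C@H]1C(C(=O)OCC)C(=O)OCC | intermediate
6 | diethyl 2-[(1R,2S,3R,4R)-4-acetoxy-2-(ethoxycarbonyl)-3-methylcyclopentyl]propanedioate | CCOC(=O)[C@@H]1[C@@H](C)[C@H](OC(C)=O)C[C@H]1C(C(=O)OCC)C(=O)OCC | intermediate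
7 | (1R,2R,3S,4R)-4-(1,3-dihydroxypropan-2-yl)-3-(hydroxymethyl)-2-methylcyclopentan-1-ol (core tetraol) | OC[C@@H]1[C@@H](C)[C@H](O)C[C@H]1C(CO)CO | intermediate
8 | (1R,2R,3S,4R)-4-(2,2-dimethyl-1,3-dioxan-5-yl)-3-(hydroxymethyl)-2-methylcyclopentan-1-ol (core diol acetonide) | OC[C@@H]1[C@@H](C)[C@H](O)C[C@H]1C2COC(C)(C)OC2 | intermediate
9 | but-3-enoic acid | C=CCC(=O)O | starting material
10 | bis(but-3-enoate) of 8 | C=CCC(=O)OC[C@@H]1[C@@H](C)[C@H](OC(=O)CC=C)C[C@H]1C2COC(C)(C)OC2 | intermediate
11 | (E)-but-2-enal (crotonaldehyde) | C/C=C/C=O | starting material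
12 | bis[(E)-5-oxopent-3-enoate] of 8 | O=C/C=C/CC(=O)OC[C@@H]1[C@@H](C)[C@H](OC(=O)C/C=C/C=O)C[C@H]1C2COC(C)(C)OC2 | intermediate
13 | bis(3,4-dibromo-5-oxopentanoate) of 8, mixture of diastereomers at the CHBr centres, not isolated | O=CC(Br)C(Br)CC(=O)OC[C@@H]1[C@@H](C)[C@H](OC(=O)CC(Br)C(Br)C=O)C[C@H]1C2COC(C)(C)OC2 | intermediate
14 | bis[(Z)-4-bromo-5-oxopent-3-enoate] of 8 | O=C/C(Br)=C/CC(=O)OC[C@@H]1[C@@H](C)[C@H](OC(=O)C/C=C(/C=O)Br)C[C@H]1C2COC(C)(C)OC2 | intermediate
15 | ethyl vinyl ether | C=COCC | starting material
16 | bis{2-[(2R,4S)-5-bromo-2-ethoxy-3,4-dihydro-2H-pyran-4-yl]acetate} of 8 | BrC1=CO[C@@H](OCC)C[C@H]1CC(=O)OC[C@@H]1[C@@H](C)[C@H](OC(=O)C[C@@H]3C[C@H](OCC)OC=C3Br)C[C@H]1C2COC(C)(C)OC2 | intermediate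
17 | 4,4,5,5-tetramethyl-2-vinyl-1,3,2-dioxaborolane | C=CB1OC(C)(C)C(C)(C)O1 | starting material
18 | bis{2-[(2R,4S)-2-ethoxy-5-vinyl-3,4-dihydro-2H-pyran-4-yl]acetate} of 8 | C=CC1=CO[C@@H](OCC)C[C@H]1CC(=O)OC[C@@H]1[C@@H](C)[C@H](OC(=O)C[C@@H]3C[C@H](OCC)OC=C3C=C)C[C@H]1C2COC(C)(C)OC2 | intermediate
19 | CNP0313563.1 | C/C=C(/C=O)[C@@H](CC=O)CC(=O)OC[C@@H]1[C@@H](C)[C@H](OC(=O)C[C@H](CC=O)/C(C=O)=C\C)C[C@H]1C(CO)CO | target

**Count**

Total steps: 11. Longest linear sequence: 11 steps (1 and 2 to 19).

**Steps most likely to fail**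

Step 9. The twofold cycloaddition may stall after one arm, the bis-enal may enolise at the C2' methylene and degrade before it reacts, or binding of both aldehydes to the catalyst may erode facial control. The fallback makes one pyran at a time on a small fragment and attaches it afterwards; it sets out from 11 and 8 and comes back at 16. Cross-metathesis of commercial methyl but-3-enoate with 11 under the conditions of step 7 would give methyl (E)-5-oxopent-3-enoate F1. Bromine and then triethylamine would lead through methyl 3,4-dibromo-5-oxopentanoate F2 to methyl (Z)-4-bromo-5-oxopent-3-enoate F3. A single chromium-catalysed cycloaddition with 15 on this small enal would give methyl 2-[(2R,4S)-5-bromo-2-ethoxy-3,4-dihydro-2H-pyran-4-yl]acetate F4, whose enantiomeric purity can be checked and raised before the core is committed. LiOH in THF/H2O would give 2-[(2R,4S)-5-bromo-2-ethoxy-3,4-dihydro-2H-pyran-4-yl]acetic acid F5, and twofold DCC/DMAP esterification of 8 with this acid returns to 16.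

Step 1. A small aliphatic enone may give poor enantio- and regiocontrol, and allenoate oligomerisation may outrun the annulation. The fallback replaces asymmetric catalysis by an enzymatic resolution; it sets out from 1 and 2 and comes back at 7. PPh3 in toluene would give racemic ethyl trans-4-acetyl-5-methylcyclopent-1-ene-1-carboxylate F6. Steps 2 and 3 applied unchanged would give racemic all-trans diethyl 2-[4-acetyl-2-(ethoxycarbonyl)-3-methylcyclopentyl]propanedioate F7 and racemic all-trans diethyl 2-[4-acetoxy-2-(ethoxycarbonyl)-3-methylcyclopentyl]propanedioate F8. Immobilised Candida antarctica lipase B in phosphate buffer/MTBE should, by the empirical rule for secondary alcohols, hydrolyse the (R)-configured ring acetate and give diethyl 2-[(1R,2S,3R,4R)-2-(ethoxycarbonyl)-4-hydroxy-3-methylcyclopentyl]propanedioate F9. This is separated from the unreacted antipode of 6 and reduced with LiAlH4 to 7. Should the enzyme prefer the other enantiomer, the recovered acetate is 6 itself and enters step 4.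

Step 8. Triethylamine may deprotonate the C2' methylene, which lies between the ester and the bromo enal, so that the double bond migrates toward the ester and the bromo enal is lost. The fallback installs bromine after the ring is formed; it sets out from 12 and comes back at 16. The chromium-catalysed cycloaddition of step 9 is run directly on 12, a β-alkyl (E)-enal of the best-behaved class, to give the bis{2-[(2R,4S)-2-ethoxy-3,4-dihydro-2H-pyran-4-yl]acetate} of 8 F10. Bromine in CH2Cl2 at −78 °C adds to each enol ether to give the bis(5,6-dibromo adduct) of 8 F11, and DBU removes HBr across C5–C6 to give 16.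

**Further compounds**

F1 | step 9 | methyl (E)-5-oxopent-3-enoate | COC(=O)C/C=C/C=O
F2 | step 9 | methyl 3,4-dibromo-5-oxopentanoate | COC(=O)CC(Br)C(Br)C=O
F3 | step 9 | methyl (Z)-4-bromo-5-oxopent-3-enoate | COC(=O)C/C=C(/C=O)Br
F4 | step 9 | methyl 2-[(2R,4S)-5-bromo-2-ethoxy-3,4-dihydro-2H-pyran-4-yl]acetate | COC(=O)C[C@@H]1C[C@H](OCC)OC=C1Br
F5 | step 9 | 2-[(2R,4S)-5-bromo-2-ethoxy-3,4-dihydro-2H-pyran-4-yl]acetic acid | OC(=O)C[C@@H]1C[C@H](OCC)OC=C1Br
F6 | step 1 | racemic ethyl trans-4-acetyl-5-methylcyclopent-1-ene-1-carboxylate | CCOC(=O)C1=CC[C@@H](C(C)=O)[C@@H]1C.CCOC(=O)C1=CC[C@H](C(C)=O)[C@H]1C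
F7 | step 1 | racemic all-trans diethyl 2-[4-acetyl-2-(ethoxycarbonyl)-3-methylcyclopentyl]propanedioate | CCOC(=O)[C@@H]1[C@@H](C)[C@H](C(C)=O)C[C@H]1C(C(=O)OCC)C(=O)OCC.CCOC(=O)[C@H]1[C@H](C)[C@@H](C(C)=O)C[C@@H]1C(C(=O)OCC)C(=O)OCC
F8 | step 1 | racemic all-trans diethyl 2-[4-acetoxy-2-(ethoxycarbonyl)-3-methylcyclopentyl]propanedioate | CCOC(=O)[C@@H]1[C@@H](C)[C@H](OC(C)=O)C[C@H]1C(C(=O)OCC)C(=O)OCC.CCOC(=O)[C@H]1[C@H](C)[C@@H](OC(C)=O)C[C@@H]1C(C(=O)OCC)C(=O)OCC
F9 | step 1 | diethyl 2-[(1R,2S,3R,4R)-2-(ethoxycarbonyl)-4-hydroxy-3-methylcyclopentyl]propanedioate | CCOC(=O)[C@@H]1[C@@H](C)[C@H](O)C[C@H]1C(C(=O)OCC)C(=O)OCC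
F10 | step 8 | bis{2-[(2R,4S)-2-ethoxy-3,4-dihydro-2H-pyran-4-yl]acetate} of 8 | C1=CO[C@@H](OCC)C[C@H]1CC(=O)OC[C@@H]1[C@@H](C)[C@H](OC(=O)C[C@@H]3C[C@H](OCC)OC=C3)C[C@H]1C2COC(C)(C)OC2
F11 | step 8 | bis(5,6-dibromo adduct) of F10, mixture at the CHBr centres | BrC1C(Br)O[C@@H](OCC)C[C@H]1CC(=O)OC[C@@H]1[C@@H](C)[C@H](OC(=O)C[C@@H]3C[C@H](OCC)OC(Br)C3Br)C[C@H]1C2COC(C)(C)OC2
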